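As the one minding Saturday's flask, I had to decide after its 50.0 s reading whether to leave it stirring as charged or to add something before 3.0 min.

all flasks: first end groups 0.10 M
- Saturday's: second end groups 0.098 M; one-sided end groups 1 mM; the very flask that is asked about, followed so far
- Wednesday's: second end groups 0.098 M; one-sided end groups 0.50 mM; run made earlier
- flask: second end groups 0.0980 M; one-sided end groups 1.00 mM; time 3.0 min

| run | time / s | links / % | first end groups / % |
|---|---|---|---|
| Saturday's | 10.0 | 18.7 | 80.8 |
| Saturday's | 25.0 | 35.6 | 64.1 |
| Saturday's | 50.0 | 52.2 | 47.9 |
| Wednesday's | 10.0 | 18.8 | 80.1 |
| Wednesday's | 25.0 | 36.9 | 62.9 |
| Wednesday's | 50.0 | 51.4 | 45.8 |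
| Wednesday's | 80.0 | 62.8 | 34.6 |

(scatter of a reading: 1 percentage point)

- each monomer carries two end groups and one-sided end groups one, which caps an end: a chain counts once for every two ends that are left, dead ends included; the units are half of the end groups of the two monomers charged
- what has gone from first end groups into another species counts as reacted, even if it can come back

* whether the average number of monomer units in a chain (unreacted monomers counted as chains of one) reaches 3.0 by 3.0 min (no / yes)
* average number of monomer units in a chain (unreacted monomers counted as chains of one) at 3.0 min

I reckoned in turnovers: the turnover count is the chain length (the number-average degree of polymerization) minus one. A capped end still counts as an end, so in both runs the length is the units, 99.0% of the first end groups charged, over the units minus the links. For an irreversible second-order reaction at near-equal charges this count climbs close to a straight line with time, so I took its slope as a clock. Saturday's reading at 50.0 s, a length of 2.12, gave 1.34 /min, the turnovers per minute.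

I tried this clock on Wednesday's run, which held half the one-sided end groups. It foretold a length of 2.79 at 80.0 s, and the links read there gave a length of 2.73. Length 3.0 needed 2.00 turnovers, which my clock reached at 1.49 min. By 3.0 min it counted 4.02, twice the need, for a length of 5.02. So I left Saturday's flask as charged and added nothing.

The forecast said yes and a length of 4.8, a little lower than my figure, and of length 3.0 it said “so it should be reached comfortably unless the reaction plateaus”.

The flask gave a length of 4.36 at 3.0 min, and the answer was yes, under this scheme:

    first end groups + second end groups ⇌ links (K = 340 /M, k = 0.241 /M/s)
    first end groups + one-sided end groups → capped ends (k = 27.6 /M/s)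
    second end groups → decomposition product (k = 8.86 × 10⁻⁶ /s)

The flask passed length 3.0 at 1.54 min, with 67.0% of its first end groups reacted. The clock, run to that moment, counted 2.06 turnovers against the 2.00 wanted. Run on to 3.0 min, it counted 4.02 where the flask had made 3.36, with links at 76.3% of the first end groups charged. By 30.0 min the links in the flask stood at 82.8%.

The earlier runs and the new flask were generated by integration for substances that don't exist; the scatter is artificial.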